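(The constants used here stand for no real mixture; no experiment stands behind them.)

Nothing is charged as E, so the autocatalytic step cannot start by itself, and while the slow uncatalysed step seeds E, the drain to Q is already taking G.

    G + X + E → D + 2 E (k1 = 8.7 M⁻² s⁻¹, Ea1 = 58.0 kJ mol⁻¹)
    G + X → D + E (k2 = 0.0011 M⁻¹ s⁻¹, Ea2 = 79.0 kJ mol⁻¹)
    Z ⇌ D, rate k3*(cs3 - [D]) while solid is left; crystals form when [D] > cs3 (cs3 = 15 mM, k3 = 0.40 s⁻¹)
    X + D → X.D (k4 = 0.011 M⁻¹ s⁻¹, Ea4 = 53.0 kJ mol⁻¹)
    G ⇌ Q (K5 = 22, k5 = 0.057 s⁻¹, Ea5 = 86.0 kJ mol⁻¹, ΔH5 = −90.0 kJ mol⁻¹)
    (constants at 90 °C)

in all of them: G 0.21 M; X 0.210 M; time 3.0 min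
- Friday's: at 90 °C until 50 s, from then on at 70 °C
- Monday's: temperature 70 °C
- Saturday's: temperature 90 °C

- what is said of D includes Z
- Z is a solid; its amount is given per volume of the solution
- the list of constants is for 90 °C, to be carried to other temperatures by the activation energies and enthalpies

1. the flask with the highest amount of D, in percent of the G charged ("all alike" if they lie within 1.5 percentage points) (Friday's / Monday's / Saturday's / all alike)
2. final D, as a percentage of the G charged, in Friday's
3. final D, as a percentage of the G charged, in Monday's
4. final D, as a percentage of the G charged, in Saturday's

**The toll.** We divide the rate of the drain by the rate of the autocatalytic step, which removes time from the problem. At 90 °C, while E grows tenfold, 0.0718 M of G goes to Q: this is the toll per decade, ln(10) times the forward drain constant over the autocatalytic constant times the X charged. At 70 °C the factors 5.3 and 3.1 lower it to 0.0418 M. E starts its climb from the seed level, where the two routes to E run equally: 0.126 mM at 90 °C and 0.0843 mM at 70 °C.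

**First way.** The charge divided by the toll gives a budget of decades, to be held against the decades from seed level to the charge. Saturday's has 2.93 against 3.22, so it falls short. Monday's has 5.02 against 3.40, so it clears the climb, but those decades are priced at 0.142 M of G as Q, which leaves 0.0680 M of the charge for D.

**Second way.** Here we keep the ledger: the charge equals E plus the toll times the decimal logarithm of E times the X charge, over the seed level times the X remaining. Each D brings one E and takes one X, and we set X.D aside. The logarithm is flat, so one pass from a trial suffices. Saturday's, tried at the break-even level 0.0312 M, gives 0.0333 M of E. Monday's, tried at a third of the charge, gives 0.0806 M. The two ways agree on the order of these flasks, but they part on size. The first way cheats, since it prices the climb up to the charge, while the ledger's E stops at 0.0806 M in Monday's.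

**Slow return.** The ledger treats Q as one-way. Over the 130 s after the 50 s mark, we reckon that Saturday's returns 33.7% of its Q, far more than the 1.56% reckoned for Monday's whole run. The window is fair, as the drain in Saturday's relaxes with a half-life of 0.194 min, shorter than 50 s. Returned G parts in the ratio of E to break-even, which adds 0.0307 M of D in Saturday's. Friday's cools at 50 s, and we leave it at the ledger figure. We commit to Monday's, with 15.9% in Friday's, 38.4% in Monday's and 30.5% in Saturday's.

**The forecast.** It names Monday's too, with 26% in Friday's, 42% in Monday's and 36% in Saturday's, and holds for Saturday's that “slow release from Q adds D late on”. Its figures stand above ours in each flask.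

**The result.** Monday's holds the most D: 36.2%, against 18.8% in Friday's and 29.9% in Saturday's. Saturday's, left until 30.0 min, stands at 80.4% with Q at 11.3%. The toll serves once more on the neighbour of Saturday's with 0.53 M of G: the climb from seed level to the X charge is priced at 0.231 M, and the G beyond it, 0.299 M, exceeds the X charge. In that flask X is the limiting reagent, ending at 0.11% of its charge, with D at 39.3%.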